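**Retrosynthetic overview**
1. Nymphaeol A ⇐ acetal removal and C4 oxidation of the tetra-MOM (2S,4R)-flavan-4-ol. Rings A and B are bought as arenes; ring C is the only ring made and is closed last.
2. Ring C ⇐ O1–C8a bond, by copper-catalysed O-arylation of the C2 hydroxyl on a C8a bromide. The plan rests on one feature of ring A: the ether carbon C8a lies para to the geranyl-bearing C6 and meta to the C5 and C7 oxygens, so the bromine of 5-bromoresorcinol marks C8a by symmetry and C2 can be set earlier in an open chain.
3. syn-1,3-Diol ⇐ chelate-controlled reduction of a β-hydroxy ketone ⇐ C4–C4a bond from the aryllithium next to bromine and an (S)-β-hydroxy N-methoxy-N-methylamide, whose carbinol centre comes from asymmetric transfer hydrogenation.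
4. Ring A piece ⇐ 5-bromoresorcinol (iodination between the hydroxyls, MOM protection, iodine–magnesium exchange, geranylation). Ring B piece ⇐ methyl 3,4-dihydroxybenzoate and N-methoxy-N-methylacetamide.

Key step: step 9

Remark: MOM = methoxymethyl and geranyl = (2E)-3,7-dimethylocta-2,6-dien-1-yl; the C4 carbinol is a spectator centre erased in step 10 and is set syn to C2 only so that single compounds are carried.
Remark: the ring carbon between the two acetal oxygens is marked with iodine before metalation, because with bromine present it cannot be lithiated there reliably (alkyllithiums exchange the bromine, amide bases may take the proton next to bromine).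

**Step 1**
Reactants: 1 5-bromoresorcinol (5-bromobenzene-1,3-diol)
Product: 2 5-bromo-2-iodobenzene-1,3-diol
Conditions: I2, NaHCO3, THF/H2O, 0 °C
Reagents that add atoms: iodine, II
Why: Electrophilic aromatic iodination under bicarbonate is expected to take the carbon between the two hydroxyls, as resorcinol and its 5-alkyl homologues do under these conditions, and the bromine further shields C4 and C6.

**Step 2**
Reactants: 2 5-bromo-2-iodobenzene-1,3-diol
Product: 3 5-bromo-2-iodo-1,3-bis(methoxymethoxy)benzene
Conditions: MOMCl, i-Pr2NEt, CH2Cl2, 0 °C → rt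
Reagents that add atoms: chloromethyl methyl ether (MOMCl), COCCl
Why: Both phenols are O-alkylated by the chloromethyl ether under amine base (Williamson-type acetal formation), which masks them and provides the coordinating groups used in steps 3 and 7.

**Step 3**
Reactants: 3 5-bromo-2-iodo-1,3-bis(methoxymethoxy)benzene; 4 geranyl bromide [(2E)-1-bromo-3,7-dimethylocta-2,6-diene]
Product: 6 5-bromo-2-geranyl-1,3-bis(methoxymethoxy)benzene, via arylmagnesium chloride 5 (not isolated)
Conditions: i-PrMgCl·LiCl, THF, −20 → 0 °C; then CuI (10 mol%), 4, −20 °C → rt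
Reagents that add atoms: none
Why: Iodine–magnesium exchange with i-PrMgCl·LiCl is far faster at the C–I bond flanked by two chelating OMOM groups than at C–Br, and the copper-catalysed allylic substitution of the hindered aryl Grignard reagent should go at the primary carbon of 4 (SN2 mode, since attack at the disubstituted γ-carbon would build a quaternary centre beside a 2,6-disubstituted ring), so the E alkene is carried over.

**Step 4**
Reactants: 7 methyl 3,4-dihydroxybenzoate
Product: 8 methyl 3,4-bis(methoxymethoxy)benzoate
Conditions: MOMCl, i-Pr2NEt, CH2Cl2, 0 °C → rt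
Reagents that add atoms: chloromethyl methyl ether (MOMCl), COCCl
Why: Williamson-type O-alkylation of the catechol with the chloromethyl ether under amine base, to which the ester is inert.

**Step 5**
Reactants: 8 methyl 3,4-bis(methoxymethoxy)benzoate; 9 N-methoxy-N-methylacetamide
Product: 11 3-[3,4-bis(methoxymethoxy)phenyl]-N-methoxy-N-methyl-3-oxopropanamide, via lithium enolate 10 (not isolated)
Conditions: 9 (2.2 equiv), LiN(i-Pr)2 (2.2 equiv), THF, −78 °C; then 8, −78 → 0 °C; aq. NH4Cl
Reagents that add atoms: none
Why: Crossed Claisen condensation, in which the amide enolate acylates on the non-enolisable aryl ester and the acidic β-keto amide formed is deprotonated by the second equivalent of enolate, which prevents a second addition.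

**Step 6**
Reactants: 11 3-[3,4-bis(methoxymethoxy)phenyl]-N-methoxy-N-methyl-3-oxopropanamide
Product: 12 (3S)-3-[3,4-bis(methoxymethoxy)phenyl]-3-hydroxy-N-methoxy-N-methylpropanamide
Conditions: RuCl(p-cymene)[(S,S)-TsDPEN] (1 mol%), HCO2H/Et3N (5:2), DMF, 40 °C
Reagents that add atoms: none
Why: Noyori asymmetric transfer hydrogenation, in which the (S,S)-TsDPEN ruthenium hydride reduces the aryl ketone with the same facial preference as for acetophenone [(S)-carbinol, priorities O > aryl > CH2], so the future C2 is set as S under catalyst control while the amide carbonyl is untouched.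

**Step 7**
Reactants: 6 5-bromo-2-geranyl-1,3-bis(methoxymethoxy)benzene; 12 (3S)-3-[3,4-bis(methoxymethoxy)phenyl]-3-hydroxy-N-methoxy-N-methylpropanamide
Product: 15 (3S)-1-[6-bromo-3-geranyl-2,4-bis(methoxymethoxy)phenyl]-3-[3,4-bis(methoxymethoxy)phenyl]-3-hydroxypropan-1-one, via aryllithium 13 (not isolated), via magnesium alkoxide 14 (not isolated)
Conditions: 6 (1.2 equiv), LiN(i-Pr)2, THF, −78 °C; 12 pre-treated with i-PrMgCl (1.0 equiv, THF, −78 °C) added at −78 °C, then → −20 °C; aq. NH4Cl
Reagents that add atoms: none
Why: Directed ortho-lithiation by the amide base removes the only ring proton of 6, which is flanked and acidified by bromine and an OMOM group, and at low temperature the aryllithium adds once to the N-methoxy-N-methylamide of the pre-formed alkoxide (Weinreb ketone synthesis) without touching the C3 carbinol centre, whose alkoxide form also keeps the amide from enolising.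

**Step 8**
Reactants: 15 (3S)-1-[6-bromo-3-geranyl-2,4-bis(methoxymethoxy)phenyl]-3-[3,4-bis(methoxymethoxy)phenyl]-3-hydroxypropan-1-one
Product: 17 (1R,3S)-1-[6-bromo-3-geranyl-2,4-bis(methoxymethoxy)phenyl]-3-[3,4-bis(methoxymethoxy)phenyl]propane-1,3-diol, via diethylboron chelate 16 (not isolated)
Conditions: Et2BOMe, THF/MeOH (4:1), −78 °C; NaBH4, −78 → −40 °C; then MeOH co-evaporation (boron leaves as Et2BOMe)
Reagents that add atoms: none
Why: Narasaka–Prasad reduction, in which the six-membered diethylboron chelate 16 is attacked by external hydride on the face that gives the 1,3-syn diol, so the new C1 centre (flavan C4) is R under control of the existing C3 centre.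

**Step 9**
Reactants: 17 (1R,3S)-1-[6-bromo-3-geranyl-2,4-bis(methoxymethoxy)phenyl]-3-[3,4-bis(methoxymethoxy)phenyl]propane-1,3-diol
Product: 18 (2S,4R)-6-geranyl-5,7,3',4'-tetrakis(methoxymethoxy)flavan-4-ol
Conditions: CuI (20 mol%), 3,4,7,8-tetramethyl-1,10-phenanthroline (40 mol%), Cs2CO3 (2 equiv), degassed toluene, 110 °C, argon
Reagents that add atoms: none
Why: Cs2CO3 and the phenanthroline-ligated monovalent copper turn the C3 hydroxyl (flavan C2–OH) into a copper alkoxide, which inserts into the neighbouring C–Br bond to give a trivalent copper aryl alkoxide and then reductively eliminates the O1–C8a aryl ether. The closest known reaction is the copper-catalysed Ullmann-type intramolecular O-arylation of secondary alcohols by aryl bromides, which gives chromans and 2-arylchromans. Ring C is closed in a six-membered exo mode (O1, C2, C3, C4, C4a, C8a), whereas closure through the C1 hydroxyl would need a four-membered ring and is not expected. No stereocentre is created: oxygen is the nucleophile and the C–O bond of the carbinol is never broken, so the 3S centre becomes 2S with retention and the 1R carbinol becomes 4R unchanged. The step needs chemoselectivity between the two hydroxyls, which ring size provides, and regiochemistry on ring A, which is fixed because the bromine sits para to the geranyl group so that only C8a can be etherified. Keeping C4 as an alcohol removes the retro-aldol, β-elimination and ring-opening pathways that a ketone would offer under hot carbonate.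

**Step 10**
Reactants: 18 (2S,4R)-6-geranyl-5,7,3',4'-tetrakis(methoxymethoxy)flavan-4-ol
Product: 19 (2S)-6-geranyl-5,7,3',4'-tetrakis(methoxymethoxy)flavanone
Conditions: Dess–Martin periodinane, CH2Cl2, 0 °C → rt
Reagents that add atoms: none
Why: Dess–Martin oxidation of the secondary benzylic alcohol runs without base, so the acetals and alkenes survive and the C2 centre of the new flavanone, which epimerises only through base-induced ring opening to the chalcone, is preserved.

**Step 11**
Reactants: 19 (2S)-6-geranyl-5,7,3',4'-tetrakis(methoxymethoxy)flavanone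
Product: 20 nymphaeol A [(2S)-6-geranyl-5,7,3',4'-tetrahydroxyflavanone]
Conditions: 3 M aq. HCl, MeOH, 40 °C
Reagents that add atoms: none
Why: Acid-catalysed acetal exchange with methanol (MOM ether cleavage) frees the four phenols, the C5 acetal peri to the carbonyl going first, and the mild temperature is chosen so that the geranyl alkenes and the C2 centre, which is stable to dilute acid, are not affected.

**Compound list**
1 | 5-bromoresorcinol | Oc1cc(O)cc(Br)c1 | starting material
2 | 5-bromo-2-iodobenzene-1,3-diol | Oc1cc(Br)cc(O)c1I | intermediate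
3 | 5-bromo-2-iodo-1,3-bis(methoxymethoxy)benzene | COCOc1cc(Br)cc(OCOC)c1I | intermediate
4 | geranyl bromide | CC(C)=CCC/C(C)=C/CBr | starting material
5 | [4-bromo-2,6-bis(methoxymethoxy)phenyl]magnesium chloride | COCOc1cc(Br)cc(OCOC)c1[Mg]Cl | intermediate
6 | 5-bromo-2-geranyl-1,3-bis(methoxymethoxy)benzene | CC(C)=CCC/C(C)=C/Cc1c(OCOC)cc(Br)cc1OCOC | intermediate
7 | methyl 3,4-dihydroxybenzoate | COC(=O)c1ccc(O)c(O)c1 | starting material
8 | methyl 3,4-bis(methoxymethoxy)benzoate | COCOc1ccc(C(=O)OC)cc1OCOC | intermediate
9 | N-methoxy-N-methylacetamide | CC(=O)N(C)OC | starting material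
10 | lithium enolate of 9 (lithium 1-[methoxy(methyl)amino]ethenolate) | C=C(O[Li])N(C)OC | intermediate
11 | 3-[3,4-bis(methoxymethoxy)phenyl]-N-methoxy-N-methyl-3-oxopropanamide | CON(C)C(=O)CC(=O)c1ccc(OCOC)c(OCOC)c1 | intermediate
12 | (3S)-3-[3,4-bis(methoxymethoxy)phenyl]-3-hydroxy-N-methoxy-N-methylpropanamide | CON(C)C(=O)C[C@H](O)c1ccc(OCOC)c(OCOC)c1 | intermediate
13 | [6-bromo-3-geranyl-2,4-bis(methoxymethoxy)phenyl]lithium | CC(C)=CCC/C(C)=C/Cc1c(OCOC)cc(Br)c([Li])c1OCOC | intermediate
14 | chloromagnesium alkoxide of 12 | CON(C)C(=O)C[C@H](O[Mg]Cl)c1ccc(OCOC)c(OCOC)c1 | intermediate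
15 | (3S)-1-[6-bromo-3-geranyl-2,4-bis(methoxymethoxy)phenyl]-3-[3,4-bis(methoxymethoxy)phenyl]-3-hydroxypropan-1-one | CC(C)=CCC/C(C)=C/Cc1c(OCOC)cc(Br)c(C(=O)C[C@H](O)c2ccc(OCOC)c(OCOC)c2)c1OCOC | intermediate
16 | diethylboron chelate (O-diethylboryl derivative) of 15 | CC(C)=CCC/C(C)=C/Cc1c(OCOC)cc(Br)c(C(=O)C[C@H](OB(CC)CC)c2ccc(OCOC)c(OCOC)c2)c1OCOC | intermediate
17 | (1R,3S)-1-[6-bromo-3-geranyl-2,4-bis(methoxymethoxy)phenyl]-3-[3,4-bis(methoxymethoxy)phenyl]propane-1,3-diol | CC(C)=CCC/C(C)=C/Cc1c(OCOC)cc(Br)c([C@H](O)C[C@H](O)c2ccc(OCOC)c(OCOC)c2)c1OCOC | intermediate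
18 | (2S,4R)-6-geranyl-5,7,3',4'-tetrakis(methoxymethoxy)flavan-4-ol | CC(C)=CCC/C(C)=C/Cc1c(OCOC)cc2c(c1OCOC)[C@H](O)C[C@@H](c1ccc(OCOC)c(OCOC)c1)O2 | intermediate
19 | (2S)-6-geranyl-5,7,3',4'-tetrakis(methoxymethoxy)flavanone | CC(C)=CCC/C(C)=C/Cc1c(OCOC)cc2c(c1OCOC)C(=O)C[C@@H](c1ccc(OCOC)c(OCOC)c1)O2 | intermediate
20 | nymphaeol A | CC(C)=CCC/C(C)=C/Cc1c(O)cc2c(c1O)C(=O)C[C@@H](c1ccc(O)c(O)c1)O2 | target

**Step count**
Total steps: 11. Longest linear sequence: 8 steps (steps 1–3 then 7–11, or steps 4–6 then 7–11).

**Steps most likely to fail**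

1. Step 9 (ring closure). Oxidative addition into the electron-rich, ortho-substituted C–Br bond may be slow, so that reductive loss of bromine or copper-mediated dehydrogenation of a benzylic carbinol overtakes C–O bond formation. The fallback sets out from 17 and returns at 18 and replaces the copper alkoxide pathway by a palladium cycle (Buchwald–Hartwig intramolecular etherification): Pd(OAc)2, 2-(di-tert-butylphosphino)-1,1'-binaphthyl, Cs2CO3, toluene, 80 °C. Zerovalent palladium inserts readily into electron-rich aryl bromides and the bulky phosphine drives C–O reductive elimination ahead of β-hydride elimination; the C2–O bond is again not broken, so C2 is retained. This fallback makes no new compound (F0).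

2. Step 7 (fragment union). Acyl transfer from the amide to the hindered aryllithium may be slower than loss of LiBr from the aryllithium (aryne formation) on warming, or than proton transfer from the amide, which would return 6. The fallback sets out from 12 and aryllithium 13 and returns at 15, using an aldehyde as a much faster electrophile at −78 °C. Amide 12 would be silylated (t-BuMe2SiCl, imidazole, DMF) to (3S)-3-[3,4-bis(methoxymethoxy)phenyl]-3-[(tert-butyldimethylsilyl)oxy]-N-methoxy-N-methylpropanamide F1 and reduced (i-Bu2AlH, THF, −78 °C) to (3S)-3-[3,4-bis(methoxymethoxy)phenyl]-3-[(tert-butyldimethylsilyl)oxy]propanal F2. Addition of 13 to this aldehyde at −78 °C should give (1RS,3S)-1-[6-bromo-3-geranyl-2,4-bis(methoxymethoxy)phenyl]-3-[3,4-bis(methoxymethoxy)phenyl]-3-[(tert-butyldimethylsilyl)oxy]propan-1-ol F3 as a pair of C1 epimers. Dess–Martin oxidation would converge both to (3S)-1-[6-bromo-3-geranyl-2,4-bis(methoxymethoxy)phenyl]-3-[3,4-bis(methoxymethoxy)phenyl]-3-[(tert-butyldimethylsilyl)oxy]propan-1-one F4, and HF·pyridine (THF) would free the C3 hydroxyl to return 15.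

3. Step 11 (global deprotection). Under protic acid the C5 or C7 phenol, or methanol, may add to the geranyl alkenes, and prolonged heating may erode C2 through ring opening. The fallback sets out from 19 and returns at 20 and avoids protic solvolysis altogether: the acetals would be cleaved by Lewis-acid-assisted transfer of the CH2OMe unit to a thiol (ZnBr2, n-PrSH, CH2Cl2, 0 °C), an aprotic reaction that is expected to be complete in minutes at low temperature. This fallback makes no new compound (F0).

**Further compounds**
F1 | step 7 | (3S)-3-[3,4-bis(methoxymethoxy)phenyl]-3-[(tert-butyldimethylsilyl)oxy]-N-methoxy-N-methylpropanamide | CON(C)C(=O)C[C@H](O[Si](C)(C)C(C)(C)C)c1ccc(OCOC)c(OCOC)c1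
F2 | step 7 | (3S)-3-[3,4-bis(methoxymethoxy)phenyl]-3-[(tert-butyldimethylsilyl)oxy]propanal | O=CC[C@H](O[Si](C)(C)C(C)(C)C)c1ccc(OCOC)c(OCOC)c1
F3 | step 7 | (1RS,3S)-1-[6-bromo-3-geranyl-2,4-bis(methoxymethoxy)phenyl]-3-[3,4-bis(methoxymethoxy)phenyl]-3-[(tert-butyldimethylsilyl)oxy]propan-1-ol | CC(C)=CCC/C(C)=C/Cc1c(OCOC)cc(Br)c(C(O)C[C@H](O[Si](C)(C)C(C)(C)C)c2ccc(OCOC)c(OCOC)c2)c1OCOC
F4 | step 7 | (3S)-1-[6-bromo-3-geranyl-2,4-bis(methoxymethoxy)phenyl]-3-[3,4-bis(methoxymethoxy)phenyl]-3-[(tert-butyldimethylsilyl)oxy]propan-1-one | CC(C)=CCC/C(C)=C/Cc1c(OCOC)cc(Br)c(C(=O)C[C@H](O[Si](C)(C)C(C)(C)C)c2ccc(OCOC)c(OCOC)c2)c1OCOC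
F0 | step 9 | none | none
F0 | step 11 | none | none
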